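## Structural features

The target is a flavanone: ring A (C4a, C5, C6, C7, C8, C8a) is fused through C4a–C8a to the dihydropyranone ring C (O1, C2, C3, C4), and the 4-hydroxyphenyl ring B sits on C2. C2 is the only stereocentre and is (S); it has no neighbouring centre to relay from. It is a benzylic aryl ether β to the C4 carbonyl, so it can be lost by reversible retro-oxa-Michael opening to the chalcone, most readily under base or once the 4'-phenol is free. Ring A is hexasubstituted: acyl at C4a, OH at C5, prenyl at C6, OH at C7, methyl at C8 and O1 at C8a. The prenyl alkene lies between two phenolic oxygens and adds either of them under acid to give a 2,2-dimethylchromane; the phloroglucinol-type ring is also easily oxidised. The real difficulty is regiochemical: O5 and O8a are both ortho to C4a and differ only in their other neighbour (C6-prenyl or C8-methyl), and closure of ring C through the wrong oxygen gives the 6-methyl-8-prenyl isomer. The key step exploits the strict alternation of oxygen-bearing carbons (C5, C7, C8a) and carbon-bearing carbons (C4a, C6, C8) around ring A. This pattern matches the polarity of a vinylketene (C8a, C6, C5, C4a) and an ynol ether (C8, C7), so ring A is assembled with every substituent in place and each oxygen in a different state: free at C8a, silylated at C7, acetal at C5.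

## Logic of the disconnections

28 back to 26 (through 27): the O–Si bonds at O7 and O4' and the O–CH2 bond at O5 are cut. The phenols stay masked until C2 exists, which separates the stereochemical step from the most sensitive functionality. The forward step must not hold a phenoxide long enough to open ring C and must not protonate the C6 side-chain alkene.

26 back to 24 and 25: the C2–C1' bond is cut. The stereocentre then becomes the last skeletal event, set by face selection on a flat ring C that cannot epimerise, and ring B arrives intact. 24 is achiral and 25 is bought. The forward step must deliver the aryl group to the Re face of C2 and protonate the metal enolate at C3 before it can expel O1.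

24 back to 22 (through 23): O1–C2 and C2–C3 are cut, C2 being a single carbon at the formate oxidation level. In 22 only O8a is free, so ring C can close in one direction only; this is where the differentiation created in the key step is used. The forward step must condense at the acetyl methyl group and cyclise under acid mild enough for the acetal at O5.

22 back to 20 and then 19: the C4–C4a bond is cut, then C4a–I. C4a is the only unsubstituted ring carbon, but acid-mediated acylation would strip the acetal and cyclise the side chain. The polarity at C4a is therefore inverted by halogen–metal exchange and the acyl group enters as an electrophile at low temperature. Halogenation must prefer the arene to the alkene, exchange must outrun deprotonation, and addition must stop at the ketone.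

19 back to 12 and 15 (through 16, 17 and 18): C8–C8a, C6–C7 and C4a–C8a are cut. Undoing the 1,2-shift also detaches C5 from C6 and reattaches it to the carbonyl carbon (future C8a) of 12, so four ring A bonds in all arise in the step. Ring A with its full substitution pattern is reduced to two acyclic pieces, a four-carbon unit (C8a, C6, C5, C4a) and a two-carbon unit (C8, C7), and no arene substitution chemistry is needed. The cascade must run shift, cycloaddition, ring opening and ring closure without diversion, with regiochemistry under polarity control.

12 back to 10, 5, 4 and on to 1 and 2: the C=N2 bond at C4 is removed to give 10. 10 is cut between the carbonyl carbon and the oxygenated alkenyl carbon to give 5 and 9 (from 8); this bond serves only to deliver the alkenyl group and is given up again in the shift. 5 comes from 4 by exchange at the acyl carbon, and 4 is cut at C2–C3 by a [3,3] shift to 1 and 2, which sets the trisubstituted alkene without any prenyl halide. The demands are single addition to the acyl group and diazo transfer at the only enolisable carbon without harm to the enol ether.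

8 back to 7 and 6: the vinyl C=C bond is undone to a C–Cl bond, then the acetal C–O bond is cut. This route to the acetal avoids chloromethyl methyl ether.

15 back to 14 and 13: O–Si is cut, then the C1–C2 bond of the alkyne, with C2 coming from a one-carbon carbenoid inserted into an acetate ester. This avoids propyne gas and a peroxide oxidant. Silylation must take place on oxygen, which the bulky silyl group secures.

## Other disconnections considered

Alternative 1: The cut is C2–C3 of ring C.
- **Forward step:** the terminal diazoketone A1, whose O8a carries a 4-silyloxybenzyl group, would be decomposed by Rh2(PTTL)4, the enantiomer that leads to the (2S)-flavanone being chosen by trial. The divalent rhodium carbenoid at C3 would insert into one of the two enantiotopic O-benzylic C–H bonds to give A2, closing ring C and setting C2 in one catalytic event.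
- **In its favour:** the C–H bond is activated by O1 and by the electron-rich arene. The conditions are neutral, so ring opening by retro-oxa-Michael reaction is not an issue during closure. All three phenols can be silylated and freed by fluoride alone.
- **Where it is better:** ring C and C2 come in one step where the chosen plan needs steps 11 and 12, and no acid is needed near the prenyl group.
- **Against it here:** an acceptor-only carbenoid is the least discriminating kind. A six-membered ring must form, while attack on the lone pair of O1 gives a five-membered oxonium ylide whose [1,2]-benzyl shift leads to a benzofuranone. The prenyl alkene and the electron-rich benzyl ring are further traps.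
- **Structure:** A1 presupposes a finished ring A in which O8a alone carries the benzyl group, which is exactly the differentiation the chosen annulation supplies.
- **Mechanism:** both plans use a diazoketone. The chosen plan uses it where polarity alone decides the outcome; the alternative uses it where a catalyst must choose between two hydrogens and several competing sites.
- **Step economy:** the endgame is shorter, but the route as a whole is not, since ring A must still be made.

Alternative 2: The cuts are O1–C2 and C3–C4.
- **Forward step:** the salicylaldehyde A3, HC(OMe)3 and a confined chiral Brønsted acid would generate a 4-methoxy ortho-quinone methide, which would add the styrene A4 in an inverse-demand [4+2] reaction to give A5.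
- **In its favour:** two bonds, ring C and C2 are made at once from two simple partners. The polarisation of the styrene places the aryl group on C2, and the free O8a again fixes the direction of closure.
- **Where it is better:** in convergence it is the better plan.
- **Against it here:** C4 arrives as a methyl ether at the alcohol oxidation level. Ether cleavage and oxidation are still needed, and the C4 stereocentre is discarded. The strong acid meets three acetals, the prenyl group and an electron-rich styrene prone to cationic oligomerisation, and the quinone methide is crowded by the C5 substituent.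
- **Structure:** A3 needs the same differentiated ring A and could be made from 19, so this is really an alternative to steps 9 to 12 only.
- **Mechanism:** a cationic cycloaddition under strong acid against an organometallic addition under near-neutral conditions.
- **Step economy:** about equal, since formylation, cycloaddition, two adjustments at C4 and deprotection match the five steps of the chosen endgame.

Alternative 3: The cut is C4a–C5 in ring A.
- **Forward step:** A6, a 2-aryl-2,3-dihydropyran-4-one carrying a β-keto ester chain, would be treated with Mg(OMe)2 or LiN(SiMe3)2. Deprotonation at C8 gives the vinylogous enolate, C4a attacks the ester, and enolisation aromatises ring A to give A7.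
- **Where it is equal:** like the chosen plan it is a de novo arene synthesis and fixes the substituent order unambiguously.
- **Where it is better:** O1 is already part of ring C, so the O5/O8a question never arises. The ring A phenols emerge free and only one silyl group must be removed, so protecting-group economy is better. It needs neither a diazo compound nor photochemistry, so it is also better on hazard.
- **Against it here:** A6 is a tricarbonyl chain with two extra epimerisable centres, and it must be built with prenyl on C6 and methyl on C8 by several regiocontrolled acylations. C2 is carried through strongly basic conditions in which deprotonation at C3 can expel O1 and erode the stereocentre. Other aldol closures compete.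
- **Mechanism:** an ionic condensation that depends on enolate site selection, against a pericyclic cascade with built-in regiocontrol. The chosen plan sets C2 only after ring A is complete.
- **Step economy:** comparable, since the saving in deprotection is offset by the assembly of the chain.

Key step: step 8

Assumption (remark on the chemistry): the (S)-configured biaryl bisphosphine is taken to direct aryl transfer to the Re face of C2 of 24, as ligands of this hand do for the corresponding face of cyclic enones; 25 is taken as purchased, and 8 is made because it is not a stock reagent.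

## Route

Step 1
Reactants: 1 2-methylbut-3-en-2-ol; 2 triethyl orthoacetate
Product: 4 ethyl 5-methylhex-4-enoate, via mixed ketene acetal 3 (not isolated)
Conditions: EtCO2H (cat.), 140 °C, EtOH distilled off
Reagents that add atoms: none
Why: Johnson–Claisen (orthoester Claisen) rearrangement: acid-catalysed exchange gives 3, whose chair [3,3] shift converts the tertiary allylic alcohol into the trisubstituted alkene of the prenyl unit; no stereocentre is formed.

Step 2
Reactants: 4 ethyl 5-methylhex-4-enoate
Product: 5 N-methoxy-N,5-dimethylhex-4-enamide
Conditions: MeNH(OMe)·HCl, i-PrMgCl, THF, −20 to 0 °C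
Reagents that add atoms: N,O-dimethylhydroxylamine hydrochloride, CNOC.Cl
Why: Direct aminolysis of the ester by the chloromagnesium amide of the hydroxylamine (Weinreb amide formation); the stable magnesium chelate stops at the amide and the alkene is inert.

Step 3
Reactants: 6 2-chloroethanol
Product: 7 1-chloro-2-(methoxymethoxy)ethane
Conditions: CH2(OMe)2 (solvent), LiBr (cat.), p-TsOH·H2O (cat.), rt
Reagents that add atoms: dimethoxymethane, COCOC
Why: Acid-catalysed transacetalisation gives the methoxymethyl ether without chloromethyl methyl ether; the large excess of the acetal drives the equilibrium.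

Step 4
Reactants: 7 1-chloro-2-(methoxymethoxy)ethane
Product: 8 (methoxymethoxy)ethene
Conditions: KOH (powder), Bu4N(HSO4) (cat.), 110 °C, product distilled out
Reagents that add atoms: none
Why: Base-mediated E2 dehydrochlorination of a 2-chloroethyl ether to the vinyl ether; the acetal is stable to hydroxide and the volatile product leaves the mixture as it forms.

Step 5
Reactants: 8 (methoxymethoxy)ethene; 5 N-methoxy-N,5-dimethylhex-4-enamide
Product: 10 2-(methoxymethoxy)-7-methylocta-1,6-dien-3-one, via 1-(methoxymethoxy)ethenyllithium 9 (not isolated)
Conditions: s-BuLi, THF, −78 °C; then 5, −78 to −20 °C; aq. NH4Cl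
Reagents that add atoms: sec-butyllithium, [Li]C(C)CC (lithium of 9 only)
Why: α-Lithiation of the vinyl ether, assisted by the acetal oxygen, gives the acyl-anion equivalent 9, which adds once to the Weinreb amide; the tetrahedral chelate persists until the quench, so the enone is released only on work-up.

Step 6
Reactants: 10 2-(methoxymethoxy)-7-methylocta-1,6-dien-3-one
Product: 12 4-diazo-2-(methoxymethoxy)-7-methylocta-1,6-dien-3-one, via trifluoroacetyl ketone 11 (not isolated)
Conditions: LiN(SiMe3)2, THF, −78 °C; CF3CO2CH2CF3; cold 5% aq. HCl; then 4-AcNHC6H4SO2N3, Et3N, H2O, MeCN, rt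
Reagents that add atoms: 2,2,2-trifluoroethyl trifluoroacetate, O=C(OCC(F)(F)F)C(F)(F)F (trifluoroacetyl group of 11 only); 4-acetamidobenzenesulfonyl azide, CC(=O)Nc1ccc(cc1)S(=O)(=O)N=[N+]=[N-]
Why: Detrifluoroacetylative diazo transfer: the enolate at C4, the only enolisable carbon, is trifluoroacetylated to 11, which is acidic enough for sulfonyl azide transfer with Et3N and then loses the trifluoroacetyl group as the N-acylsulfonamide. The crystalline acetamido azide is chosen as a safer transfer reagent than methanesulfonyl azide.

Step 7
Reactants: 13 ethyl acetate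
Product: 15 1-(triisopropylsilyloxy)propyne, via lithium ynolate 14 (not isolated)
Conditions: CH2Br2, lithium 2,2,6,6-tetramethylpiperidide, THF, −78 °C; 13; LiN(SiMe3)2; n-BuLi, −78 °C to rt; then i-Pr3SiCl, −78 to 0 °C
Reagents that add atoms: dibromomethane, BrCBr; triisopropylsilyl chloride, CC(C)[Si](Cl)(C(C)C)C(C)C; n-butyllithium, [Li]CCCC (lithium of 14 only)
Why: Kowalski ynolate synthesis: dibromomethyllithium adds to the ester, bromine–lithium exchange on the derived bromo enolate triggers a 1,2-shift with loss of bromide to give 14, and the bulky silyl chloride reacts at oxygen. No propyne gas or peroxide is needed.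

Step 8
Reactants: 12 4-diazo-2-(methoxymethoxy)-7-methylocta-1,6-dien-3-one; 15 1-(triisopropylsilyloxy)propyne
Product: 19 5-(methoxymethoxy)-2-methyl-4-(3-methylbut-2-enyl)-3-(triisopropylsilyloxy)phenol, via vinylketene 16 (not isolated), via 4-vinylcyclobutenone 17 (not isolated), via dienylketene 18 (not isolated)
Conditions: hν (medium-pressure Hg lamp, Pyrex filter, FEP flow coil), 15 (1.5 equiv), degassed CH2Cl2, 25 °C; then PhMe, 80 °C
Reagents that add atoms: none
Why: This is the Danheiser benzannulation in its photochemical Wolff variant with a siloxyalkyne as ketenophile. Light expels N2 from 12 and the 1-(methoxymethoxy)ethenyl group shifts from the carbonyl carbon to C4 to give 16; this shift joins the future C5 to C6, so four ring A bonds arise in the step (C5–C6 by migration and the three below). The nucleophilic, methyl-bearing carbon of 15 attacks the ketene carbon and the silyloxy carbon bonds to the ketene α-carbon in a [2+2] cycloaddition (C8–C8a and C6–C7), giving 17. Strain drives conrotatory 4π opening of 17 to 18, and ring A closes by thermal disrotatory 6π electrocyclisation between the ketene carbon and the terminal CH2 (C4a–C8a), followed by tautomerisation of the cyclohexadienone to the phenol. No stereocentre is formed: the quaternary carbon of 17 is transient, and only the 3E isomer of 18 can close, which the reversible ring opening supplies. The regiochemistry needed (methyl between O8a and O7, prenyl between O7 and O5, free OH only at C8a) follows from the polarity of ketene and ynol ether and from the ketene oxygen becoming the phenol. The Wolff shift must outrun a carbene 1,2-hydrogen shift from the prenyl CH2, which the concerted reaction of the s-Z conformer under direct irradiation favours. The electron-rich ynol ether outcompetes the unactivated prenyl alkene for the ketene, and excess 15 with the low ketene concentration in flow limits acylation of 19 by 16.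

Step 9
Reactants: 19 5-(methoxymethoxy)-2-methyl-4-(3-methylbut-2-enyl)-3-(triisopropylsilyloxy)phenol
Product: 20 2-iodo-3-(methoxymethoxy)-6-methyl-4-(3-methylbut-2-enyl)-5-(triisopropylsilyloxy)phenol
Conditions: N-iodosuccinimide (1.0 equiv), MeCN, −20 °C, dark
Reagents that add atoms: N-iodosuccinimide, O=C1CCC(=O)N1I
Why: Electrophilic aromatic iodination: C4a is the only free ring position and lies ortho to the free phenol and the acetal oxygen and para to the silyl ether, so it should react far faster than the trisubstituted alkene under neutral conditions at low temperature.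

Step 10
Reactants: 20 2-iodo-3-(methoxymethoxy)-6-methyl-4-(3-methylbut-2-enyl)-5-(triisopropylsilyloxy)phenol
Product: 22 1-[2-hydroxy-6-(methoxymethoxy)-3-methyl-5-(3-methylbut-2-enyl)-4-(triisopropylsilyloxy)phenyl]ethanone, via dilithio phenolate 21 (not isolated)
Conditions: n-BuLi (2.2 equiv), THF, −78 °C; then MeC(O)N(OMe)Me, −78 to 0 °C; aq. NH4Cl
Reagents that add atoms: N-methoxy-N-methylacetamide, CC(=O)N(C)OC; n-butyllithium, [Li]CCCC (lithium of 21 only)
Why: The first equivalent deprotonates the phenol and the second effects iodine–lithium exchange, which is much faster than benzylic deprotonation. Aryllithium 21, chelated by the acetal oxygen, is acylated by the Weinreb amide and stops at the ketone.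

Step 11
Reactants: 22 1-[2-hydroxy-6-(methoxymethoxy)-3-methyl-5-(3-methylbut-2-enyl)-4-(triisopropylsilyloxy)phenyl]ethanone
Product: 24 5-(methoxymethoxy)-8-methyl-6-(3-methylbut-2-enyl)-7-(triisopropylsilyloxy)-4H-chromen-4-one, via enaminone 23 (not isolated)
Conditions: Me2NCH(OMe)2, PhMe, 90 °C; then AcOH, 60 °C
Reagents that add atoms: N,N-dimethylformamide dimethyl acetal, COC(OC)N(C)C
Why: Condensation of the acetyl methyl group with the formamide acetal gives 23. Mild acid then promotes addition of the only free phenol (O8a) to the β-carbon and loss of dimethylamine, closing ring C as the chromone with O1 next to the C8 methyl group by construction.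

Step 12
Reactants: 24 5-(methoxymethoxy)-8-methyl-6-(3-methylbut-2-enyl)-7-(triisopropylsilyloxy)-4H-chromen-4-one; 25 [4-(tert-butyldimethylsilyloxy)phenyl]boronic acid
Product: 26 (2S)-2-[4-(tert-butyldimethylsilyloxy)phenyl]-5-(methoxymethoxy)-8-methyl-6-(3-methylbut-2-enyl)-7-(triisopropylsilyloxy)chroman-4-one
Conditions: [Rh(OH)(cod)]2 (cat., cod = cycloocta-1,5-diene), (S)-6,6'-dimethoxy-2,2'-bis[bis(3,4,5-trifluorophenyl)phosphino]biphenyl, 25 (3 equiv), PhMe/H2O, 25 °C
Reagents that add atoms: none
Why: Hayashi–Miyaura asymmetric 1,4-addition to a chromone: transmetallation gives an aryl complex of monovalent rhodium that inserts the C2=C3 bond, and water protonates the resulting enolate. The chiral bisphosphine shields the Si face of C2, so the aryl group is delivered to the Re face and C2 becomes (S); the mirror-image ligand would be used should the sense prove opposite. The electron-poor ligand allows base-free conditions at room temperature, which avoid opening of ring C.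

Step 13
Reactants: 26 (2S)-2-[4-(tert-butyldimethylsilyloxy)phenyl]-5-(methoxymethoxy)-8-methyl-6-(3-methylbut-2-enyl)-7-(triisopropylsilyloxy)chroman-4-one
Product: 28 (2S)-5,7-dihydroxy-2-(4-hydroxyphenyl)-8-methyl-6-(3-methylbut-2-enyl)chroman-4-one, via 5-O-methoxymethyl flavanone 27 (not isolated)
Conditions: Bu4NF, AcOH (1:1), THF, 0 °C to rt; aqueous wash; then 3 M HCl, MeOH, 40 °C
Reagents that add atoms: none
Why: Acetic acid-buffered fluoride cleaves both aryl silyl ethers without leaving a free phenoxide, so base-induced retro-oxa-Michael opening at C2 is avoided. The remaining acetal is peri to the C4 carbonyl and is methanolysed by dilute acid at mild temperature, short of conditions that protonate the prenyl alkene; C2 is untouched.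

## Compound list

1 | 2-methylbut-3-en-2-ol | CC(C)(O)C=C | starting material
2 | triethyl orthoacetate | CCOC(C)(OCC)OCC | starting material
3 | 1-ethoxy-1-[(2-methylbut-3-en-2-yl)oxy]ethene | C=C(OCC)OC(C)(C)C=C | intermediate
4 | ethyl 5-methylhex-4-enoate | CCOC(=O)CCC=C(C)C | intermediate
5 | N-methoxy-N,5-dimethylhex-4-enamide | CON(C)C(=O)CCC=C(C)C | intermediate
6 | 2-chloroethanol | OCCCl | starting material
7 | 1-chloro-2-(methoxymethoxy)ethane | COCOCCCl | intermediate
8 | (methoxymethoxy)ethene | C=COCOC | intermediate
9 | 1-(methoxymethoxy)ethenyllithium | [Li]C(=C)OCOC | intermediate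
10 | 2-(methoxymethoxy)-7-methylocta-1,6-dien-3-one | C=C(OCOC)C(=O)CCC=C(C)C | intermediate
11 | 1,1,1-trifluoro-3-[2-(methoxymethoxy)prop-2-enoyl]-6-methylhept-5-en-2-one (racemic) | C=C(OCOC)C(=O)C(CC=C(C)C)C(=O)C(F)(F)F | intermediate
12 | 4-diazo-2-(methoxymethoxy)-7-methylocta-1,6-dien-3-one | C=C(OCOC)C(=O)C(=[N+]=[N-])CC=C(C)C | intermediate
13 | ethyl acetate | CCOC(C)=O | starting material
14 | lithium prop-1-yn-1-olate | CC#C[O-].[Li+] | intermediate
15 | 1-(triisopropylsilyloxy)propyne | CC#CO[Si](C(C)C)(C(C)C)C(C)C | intermediate
16 | 2-[1-(methoxymethoxy)ethenyl]-5-methylhexa-1,4-dien-1-one | O=C=C(CC=C(C)C)C(=C)OCOC | intermediate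
17 | 4-[1-(methoxymethoxy)ethenyl]-2-methyl-4-(3-methylbut-2-enyl)-3-(triisopropylsilyloxy)cyclobut-2-en-1-one (racemic) | CC1=C(O[Si](C(C)C)(C(C)C)C(C)C)C(CC=C(C)C)(C(=C)OCOC)C1=O | intermediate
18 | (3E)-5-(methoxymethoxy)-2-methyl-4-(3-methylbut-2-enyl)-3-(triisopropylsilyloxy)hexa-1,3,5-trien-1-one | O=C=C(C)/C(O[Si](C(C)C)(C(C)C)C(C)C)=C(CC=C(C)C)\C(=C)OCOC | intermediate
19 | 5-(methoxymethoxy)-2-methyl-4-(3-methylbut-2-enyl)-3-(triisopropylsilyloxy)phenol | Cc1c(O)cc(OCOC)c(CC=C(C)C)c1O[Si](C(C)C)(C(C)C)C(C)C | intermediate
20 | 2-iodo-3-(methoxymethoxy)-6-methyl-4-(3-methylbut-2-enyl)-5-(triisopropylsilyloxy)phenol | Cc1c(O)c(I)c(OCOC)c(CC=C(C)C)c1O[Si](C(C)C)(C(C)C)C(C)C | intermediate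
21 | lithium 2-lithio-3-(methoxymethoxy)-6-methyl-4-(3-methylbut-2-enyl)-5-(triisopropylsilyloxy)phenolate | [Li+].[O-]c1c(C)c(O[Si](C(C)C)(C(C)C)C(C)C)c(CC=C(C)C)c(OCOC)c1[Li] | intermediate
22 | 1-[2-hydroxy-6-(methoxymethoxy)-3-methyl-5-(3-methylbut-2-enyl)-4-(triisopropylsilyloxy)phenyl]ethanone | CC(=O)c1c(O)c(C)c(O[Si](C(C)C)(C(C)C)C(C)C)c(CC=C(C)C)c1OCOC | intermediate
23 | (2E)-3-(dimethylamino)-1-[2-hydroxy-6-(methoxymethoxy)-3-methyl-5-(3-methylbut-2-enyl)-4-(triisopropylsilyloxy)phenyl]prop-2-en-1-one | CN(C)/C=C/C(=O)c1c(O)c(C)c(O[Si](C(C)C)(C(C)C)C(C)C)c(CC=C(C)C)c1OCOC | intermediate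
24 | 5-(methoxymethoxy)-8-methyl-6-(3-methylbut-2-enyl)-7-(triisopropylsilyloxy)-4H-chromen-4-one | Cc1c(O[Si](C(C)C)(C(C)C)C(C)C)c(CC=C(C)C)c(OCOC)c2c(=O)ccoc12 | intermediate
25 | [4-(tert-butyldimethylsilyloxy)phenyl]boronic acid | CC(C)(C)[Si](C)(C)Oc1ccc(cc1)B(O)O | starting material
26 | (2S)-2-[4-(tert-butyldimethylsilyloxy)phenyl]-5-(methoxymethoxy)-8-methyl-6-(3-methylbut-2-enyl)-7-(triisopropylsilyloxy)chroman-4-one | CC(C)=CCc1c(O[Si](C(C)C)(C(C)C)C(C)C)c(C)c2c(c1OCOC)C(=O)C[C@@H](c1ccc(O[Si](C)(C)C(C)(C)C)cc1)O2 | intermediate
27 | (2S)-7-hydroxy-2-(4-hydroxyphenyl)-5-(methoxymethoxy)-8-methyl-6-(3-methylbut-2-enyl)chroman-4-one | CC(C)=CCc1c(O)c(C)c2c(c1OCOC)C(=O)C[C@@H](c1ccc(O)cc1)O2 | intermediate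
28 | (2S)-5,7-dihydroxy-2-(4-hydroxyphenyl)-8-methyl-6-(3-methylbut-2-enyl)chroman-4-one | CC(C)=CCc1c(O)c(C)c2c(c1O)C(=O)C[C@@H](c1ccc(O)cc1)O2 | target

## Step count and least certain steps

Total step count: 13. Longest linear sequence: 10 steps (1, 2, 5, 6, 8, 9, 10, 11, 12, 13); steps 3 and 4 and step 7 are side branches.

Step 8 (key step).
- **Risk:** the carbene formed on loss of N2 carries a CH2 group on the diazo carbon, so a 1,2-hydrogen shift to a dienone can compete with the Wolff shift, above all from the s-E conformer. The phenol formed can also be acylated by the ketene before the alkyne captures it.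
- **Fallback:** the same vinylketene 16 is generated thermally, without a carbene. The fallback sets out from 4 and 15 and rejoins the route at 19.
- **Sequence:** ester 4 is C-acetylated (LiN(i-Pr)2, THF, −78 °C, then 1-acetylimidazole) to ethyl 2-acetyl-5-methylhex-4-enoate F1. O-alkylation of its sodium enolate with chloromethyl methyl ether, generated in solution from dimethoxymethane and acetyl chloride with ZnBr2 (cat.), gives ethyl 3-(methoxymethoxy)-2-(3-methylbut-2-enyl)but-2-enoate F2. Saponification (LiOH, aqueous THF, acidification to pH 5) gives 3-(methoxymethoxy)-2-(3-methylbut-2-enyl)but-2-enoic acid F3. 1-Chloro-N,N,2-trimethylprop-1-en-1-amine converts F3 under neutral conditions into 3-(methoxymethoxy)-2-(3-methylbut-2-enyl)but-2-enoyl chloride F4. Slow addition of F4 to Et3N and 15 in toluene at 80 °C should effect 1,4-dehydrochlorination to 16, which then follows the thermal cascade through 17 and 18 to 19.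

Step 10.
- **Risk:** the hindered, doubly flanked aryllithium may take a proton from the acetamide rather than add to it, or be alkylated by the butyl iodide formed in the exchange. In step 9, which feeds it, iodine transfer to the prenyl alkene may also compete.
- **Fallback:** it sets out from 19, avoids both halogenation and organolithium chemistry, and rejoins the route at 22.
- **Sequence:** magnesium-mediated ortho-formylation of the phenol (Casnati–Skattebøl conditions: MgCl2, Et3N, paraformaldehyde, MeCN, 70 °C) should give 2-hydroxy-6-(methoxymethoxy)-3-methyl-5-(3-methylbut-2-enyl)-4-(triisopropylsilyloxy)benzaldehyde F5. Addition of MeMgBr (3 equiv, THF, 0 °C) gives racemic 2-(1-hydroxyethyl)-3-(methoxymethoxy)-6-methyl-4-(3-methylbut-2-enyl)-5-(triisopropylsilyloxy)phenol F6, and oxidation of the benzylic alcohol with MnO2 in CH2Cl2 gives 22.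

Step 12.
- **Risk:** insertion into the electron-rich chromone, a vinylogous ester, may be slow, so that protodeboronation of 25 consumes the aryl donor. Facial selectivity may be insufficient, or the rhodium enolate may open ring C.
- **Fallback:** the stereocentre is set by kinetic resolution instead. The fallback sets out from 22 and rejoins the route at 26.
- **Sequence:** Kabbe-type condensation of 22 with 4-(tert-butyldimethylsilyloxy)benzaldehyde (pyrrolidine, EtOH, 50 °C) should give racemic 2-[4-(tert-butyldimethylsilyloxy)phenyl]-5-(methoxymethoxy)-8-methyl-6-(3-methylbut-2-enyl)-7-(triisopropylsilyloxy)chroman-4-one F7. Asymmetric transfer hydrogenation with RuCl[(R,R)-TsDPEN](p-cymene) and HCO2H/Et3N should reduce the (2R)-ketone faster, to (2R,4R)-2-[4-(tert-butyldimethylsilyloxy)phenyl]-5-(methoxymethoxy)-8-methyl-6-(3-methylbut-2-enyl)-7-(triisopropylsilyloxy)chroman-4-ol F8. The unreacted (2S)-ketone 26 is recovered by chromatography at slightly more than half conversion.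

Step 13.
- **Risk:** during the acid stage, once O7 is free, a phenolic oxygen may add to the protonated prenyl alkene and close a dimethylchromane ring. Prolonged exposure may also erode C2 through ring opening.
- **Fallback:** the acid step is moved to the achiral chromone, where O7 is still silylated. The fallback sets out from 24 and rejoins the route at 28.
- **Sequence:** methanolysis of the acetal of 24 (HCl, MeOH, rt) gives 5-hydroxy-8-methyl-6-(3-methylbut-2-enyl)-7-(triisopropylsilyloxy)-4H-chromen-4-one F9. The rhodium-catalysed addition of 25 under the conditions of step 12 gives (2S)-2-[4-(tert-butyldimethylsilyloxy)phenyl]-5-hydroxy-8-methyl-6-(3-methylbut-2-enyl)-7-(triisopropylsilyloxy)chroman-4-one F10. Buffered fluoride alone (Bu4NF, AcOH, THF) then releases 28.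

## Further compounds

F1 | step 8 | ethyl 2-acetyl-5-methylhex-4-enoate (racemic) | CCOC(=O)C(CC=C(C)C)C(C)=O
F2 | step 8 | ethyl 3-(methoxymethoxy)-2-(3-methylbut-2-enyl)but-2-enoate | CCOC(=O)C(CC=C(C)C)=C(C)OCOC
F3 | step 8 | 3-(methoxymethoxy)-2-(3-methylbut-2-enyl)but-2-enoic acid | OC(=O)C(CC=C(C)C)=C(C)OCOC
F4 | step 8 | 3-(methoxymethoxy)-2-(3-methylbut-2-enyl)but-2-enoyl chloride | ClC(=O)C(CC=C(C)C)=C(C)OCOC
F5 | step 10 | 2-hydroxy-6-(methoxymethoxy)-3-methyl-5-(3-methylbut-2-enyl)-4-(triisopropylsilyloxy)benzaldehyde | O=Cc1c(O)c(C)c(O[Si](C(C)C)(C(C)C)C(C)C)c(CC=C(C)C)c1OCOC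
F6 | step 10 | 2-(1-hydroxyethyl)-3-(methoxymethoxy)-6-methyl-4-(3-methylbut-2-enyl)-5-(triisopropylsilyloxy)phenol (racemic) | CC(O)c1c(O)c(C)c(O[Si](C(C)C)(C(C)C)C(C)C)c(CC=C(C)C)c1OCOC
F7 | step 12 | 2-[4-(tert-butyldimethylsilyloxy)phenyl]-5-(methoxymethoxy)-8-methyl-6-(3-methylbut-2-enyl)-7-(triisopropylsilyloxy)chroman-4-one (racemic) | CC(C)=CCc1c(O[Si](C(C)C)(C(C)C)C(C)C)c(C)c2c(c1OCOC)C(=O)CC(c1ccc(O[Si](C)(C)C(C)(C)C)cc1)O2
F8 | step 12 | (2R,4R)-2-[4-(tert-butyldimethylsilyloxy)phenyl]-5-(methoxymethoxy)-8-methyl-6-(3-methylbut-2-enyl)-7-(triisopropylsilyloxy)chroman-4-ol | CC(C)=CCc1c(O[Si](C(C)C)(C(C)C)C(C)C)c(C)c2c(c1OCOC)[C@H](O)C[C@H](c1ccc(O[Si](C)(C)C(C)(C)C)cc1)O2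
F9 | step 13 | 5-hydroxy-8-methyl-6-(3-methylbut-2-enyl)-7-(triisopropylsilyloxy)-4H-chromen-4-one | Cc1c(O[Si](C(C)C)(C(C)C)C(C)C)c(CC=C(C)C)c(O)c2c(=O)ccoc12
F10 | step 13 | (2S)-2-[4-(tert-butyldimethylsilyloxy)phenyl]-5-hydroxy-8-methyl-6-(3-methylbut-2-enyl)-7-(triisopropylsilyloxy)chroman-4-one | CC(C)=CCc1c(O[Si](C(C)C)(C(C)C)C(C)C)c(C)c2c(c1O)C(=O)C[C@@H](c1ccc(O[Si](C)(C)C(C)(C)C)cc1)O2
A1 | alternative 1 | 2-diazo-1-[2-{[4-(tert-butyldimethylsilyloxy)phenyl]methoxy}-4,6-bis(tert-butyldimethylsilyloxy)-3-methyl-5-(3-methylbut-2-enyl)phenyl]ethanone | [N-]=[N+]=CC(=O)c1c(OCc2ccc(O[Si](C)(C)C(C)(C)C)cc2)c(C)c(O[Si](C)(C)C(C)(C)C)c(CC=C(C)C)c1O[Si](C)(C)C(C)(C)C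
A2 | alternative 1 | (2S)-5,7-bis(tert-butyldimethylsilyloxy)-2-[4-(tert-butyldimethylsilyloxy)phenyl]-8-methyl-6-(3-methylbut-2-enyl)chroman-4-one | CC(C)=CCc1c(O[Si](C)(C)C(C)(C)C)c(C)c2c(c1O[Si](C)(C)C(C)(C)C)C(=O)C[C@@H](c1ccc(O[Si](C)(C)C(C)(C)C)cc1)O2
A3 | alternative 2 | 2-hydroxy-4,6-bis(methoxymethoxy)-3-methyl-5-(3-methylbut-2-enyl)benzaldehyde | O=Cc1c(O)c(C)c(OCOC)c(CC=C(C)C)c1OCOC
A4 | alternative 2 | 1-ethenyl-4-(methoxymethoxy)benzene | C=Cc1ccc(OCOC)cc1
A5 | alternative 2 | (2S,4S)-4-methoxy-5,7-bis(methoxymethoxy)-2-[4-(methoxymethoxy)phenyl]-8-methyl-6-(3-methylbut-2-enyl)chroman | CC(C)=CCc1c(OCOC)c(C)c2c(c1OCOC)[C@@H](OC)C[C@@H](c1ccc(OCOC)cc1)O2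
A6 | alternative 3 | methyl 2-(3-methylbut-2-enyl)-3-oxo-4-{(2S)-4-oxo-2-[4-(triisopropylsilyloxy)phenyl]-3,4-dihydro-2H-pyran-6-yl}pentanoate (mixture of epimers at the two chain carbons) | COC(=O)C(CC=C(C)C)C(=O)C(C)C1=CC(=O)C[C@@H](c2ccc(O[Si](C(C)C)(C(C)C)C(C)C)cc2)O1
A7 | alternative 3 | (2S)-5,7-dihydroxy-8-methyl-6-(3-methylbut-2-enyl)-2-(4-triisopropylsilyloxyphenyl)chroman-4-one | CC(C)=CCc1c(O)c(C)c2c(c1O)C(=O)C[C@@H](c1ccc(O[Si](C(C)C)(C(C)C)C(C)C)cc1)O2
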